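The summer readings average 34.1% target, which is a leftover: about 65.9% of the starting material in the summer flask has not become target, and the readings are already flat from the first one at 2.00 h. You have these flasks, and these questions:

| flask | starting material | second substrate | coupling partner | free catalyst | temperature | remark | time |
|---|---|---|---|---|---|---|---|
| summer | 20 mM | 20 mM | 22 mM | 0.26 mM | 110 °C | the very flask that is asked about, followed so far |  |
| dawn | 20 mM | 10 mM | 22 mM | 0.26 mM | 105 °C | run made earlier |  |
| flask | 20 mM | 20.0 mM | 22.0 mM | 0.26 mM | 110 °C |  | 40 h |

summer run (percent of the starting material charged): time / h: target / % = 2.00: 34.4; 6.00: 33.7; 12.0: 34.2; 20.0: 34.5; 25.0: 33.8; 30.0: 33.7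

dawn run (percent of the starting material charged): time / min: target / % = 4.00: 9.7; 6.00: 14.2; 10.0: 20.5; 20.0: 30.3; 30.0: 37.3; 50.0: 42.2

(scatter of a reading: 0.3 percentage points)

- target that was removed still counts
- the numbers in the tables scatter with a standard deviation of 0.3 percentage points
- what may be going on: starting material + free catalyst <-> catalyst intermediate A; coupling partner + catalyst intermediate A -> free catalyst + target; second substrate + free catalyst <-> catalyst intermediate B; coupling partner + catalyst intermediate B -> free catalyst + second product; catalyst intermediate A -> spent catalyst
- additions bring no volume worth counting

- south-east: at 40 h add free catalyst, 100% of the amount charged, then wait 3.0 d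
- south-west: at 40 h take out 90% of the target then present, then wait 3.0 d
- north-east: at 40 h add coupling partner, 100% of the amount charged, then wait 3.0 d
- west: change nothing and wait 3.0 d more
- north-west: at 40 h raise the temperature by 20 K, then wait 3.0 d

- target, in percent of the starting material first charged, at 40 h
- what to do for the largest gain in target; "none" if nothing gains more than 2 percentage points (south-east / south-west / north-east / west / north-west / none)
- target present, with what was taken out counted in, in percent of the starting material first charged, after south-west
- target present, with what was taken out counted in, in percent of the starting material first charged, after north-west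

Build the summer flask up step by step. Take the main cycle first: free catalyst binds starting material as catalyst intermediate A, and coupling partner turns that over into target. With c(coupling partner) at 22.0 mM against 20 mM of starting material, the starting material is the limiting reagent of this cycle, and full conversion needs 76.9 turnovers per catalyst.

Now add the loss of catalyst intermediate A to spent catalyst. The summer plateau of 34.1% is 26.2 turnovers to target per catalyst charged, fewer than the need, so in the summer flask control passes here from the reagents to the catalyst's life. The rate in the dawn run falls as well: it fell ten times between the first reading and the last interval, with target at 42.2% in the last reading. The loss step holds no coupling partner and the turnover step does, so at catalyst intermediate A the rate of making target over the rate of losing catalyst rises in proportion to c(coupling partner).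

Add the rest: second substrate also borrows free catalyst and spends coupling partner on second product. So at fixed charges of catalyst, starting material and second substrate, I carry one number. The summer plateau reads 6.82 mM of target on 22.0 mM of coupling partner, or 31.0%: this share of the coupling partner offered that ends as target is the partner yield. You should expect it to hold roughly when c(coupling partner) changes.

My own reckoning for 40 h is the plateau, since the readings spread over 0.8 percentage points at a scatter of 0.3 points. I read the flat readings as lost catalyst, and on that reading I expect no gain from removal, heat or extra coupling partner, so I look to fresh catalyst.

The forecast says 34.1% now, 34.1% after south-west and 34.1% after north-west, and it picks south-east as the best move on the grounds that “fresh catalyst uses the residual partner”.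

The flask gives 34.2%, 34.2% after south-west and 34.2% after north-west, and south-east wins with 6.3 points, so the forecast held. Spent catalyst already stands at >99.9% at 4.00 h. The fresh dose equals the first charge and meets the 22.6% of coupling partner still free at 40.0 h, so the partner yield gives an estimate of 7.7 points, somewhat more than the 6.3 points found.

    starting material + free catalyst ⇌ catalyst intermediate A (K = 86.0 M⁻¹, k = 9.32 M⁻¹ s⁻¹, Ea = 39.0 kJ mol⁻¹, ΔH = −15.0 kJ mol⁻¹)
    coupling partner + catalyst intermediate A → free catalyst + target (k = 4.33 M⁻¹ s⁻¹, Ea = 40.0 kJ mol⁻¹)
    second substrate + free catalyst ⇌ catalyst intermediate B (K = 50.0 M⁻¹, k = 5.86 M⁻¹ s⁻¹, Ea = 40.0 kJ mol⁻¹, ΔH = −42.0 kJ mol⁻¹)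
    coupling partner + catalyst intermediate B → free catalyst + second product (k = 53.3 M⁻¹ s⁻¹, Ea = 40.0 kJ mol⁻¹)
    catalyst intermediate A → spent catalyst (k = 0.00195 s⁻¹, Ea = 109 kJ mol⁻¹)
    (constants at 110 °C)

Try the same flask with 55 mM of coupling partner: the partner yield gives 85.2% target. The computed flask gives 93.9%.

Readings and results were computed for an exercise; the scatter is artificial.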